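**Retrosynthetic overview**

- The depside ester bond between rings A and B is cut to 3-chloro-2,4-dimethoxy-6-propylbenzoyl chloride and the C4 hydroxyl of 2,4-dihydroxy-6-pentylbenzaldehyde (from olivetol). The ring B carboxyl is raised from the aldehyde afterwards, and the ring A C2 hydroxyl is freed last from its methyl ether.
- Ring A is cut at C3–C4 and C5–C6 into a 2-pyranone diene and 1,1-dimethoxyethene, joined by an inverse-electron-demand Diels–Alder reaction that then sheds CO2 and methanol.
- Feature used: on ring A the chlorine at C3 lies between the oxygen-bearing C2 and C4, with the carboxyl at C1 and propyl at C6. C1, C2, C3 and C6 correspond to C5, C4, C3 and C6 of a 4-oxy-2-pyranone whose C3 is the only free ring carbon, so chlorination has no choice of site; C4 (OMe) and C5 (H) come from the ketene acetal.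
- The pyranone comes from dimethyl 3-oxoglutarate and butanoyl chloride by C-acylation and lactonisation, then C3 chlorination and O-methylation.
- Ring order: ring B is bought as olivetol; the pyranone ring is made in step 2 and converted into ring A in step 5; no other ring is formed.

Key step: step 5

Remark: the target has no stereocentre; bridged lactone 8 forms as a racemate and its two bridgehead centres vanish within the same step; 1,1-dimethoxyethene is taken as a purchasable reagent.

**Route**

Step 1
Reactants: 1 dimethyl 3-oxoglutarate; 2 butanoyl chloride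
Product: 3 dimethyl 2-butanoyl-3-oxopentanedioate
Conditions: MgCl2 (1.0 equiv), pyridine (2.0 equiv), CH2Cl2, 0 °C; then 2 (1.0 equiv), 0 °C to rt; 1 M HCl work-up
Reagents that add atoms: none
Why: The MgCl2 chelate of the β-keto diester is deprotonated by pyridine and C-acylated by the acid chloride, and the chelated, more acidic product resists a second acylation (C-acylation of a magnesium β-keto ester enolate under soft enolisation).

Step 2
Reactants: 3 dimethyl 2-butanoyl-3-oxopentanedioate
Product: 4 methyl 4-hydroxy-2-oxo-6-propyl-2H-pyran-5-carboxylate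
Conditions: conc. H2SO4, 0 °C to rt; poured onto ice
Reagents that add atoms: none
Why: In strong acid the enol oxygen of the butanoyl ketone attacks the remote CH2CO2Me ester through a six-membered transition state and methanol is expelled, the only lactone this triketone can form (acid-mediated enol lactonisation of a 3,5-dioxo ester to a 4-hydroxy-2-pyranone).

Step 3
Reactants: 4 methyl 4-hydroxy-2-oxo-6-propyl-2H-pyran-5-carboxylate
Product: 5 methyl 3-chloro-4-hydroxy-2-oxo-6-propyl-2H-pyran-5-carboxylate
Conditions: N-chlorosuccinimide (1.05 equiv), MeCN, rt, dark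
Reagents that add atoms: N-chlorosuccinimide, O=C1CCC(=O)N1Cl
Why: C3 is the nucleophilic central carbon of the vinylogous acid and the only unsubstituted ring position, so ionic electrophilic chlorination can only occur there (α-chlorination of a cyclic 1,3-dicarbonyl enol).

Step 4
Reactants: 5 methyl 3-chloro-4-hydroxy-2-oxo-6-propyl-2H-pyran-5-carboxylate
Product: 6 methyl 3-chloro-4-methoxy-2-oxo-6-propyl-2H-pyran-5-carboxylate
Conditions: Me2SO4 (1.2 equiv), K2CO3, acetone, reflux
Reagents that add atoms: dimethyl sulfate, COS(=O)(=O)OC
Why: The potassium salt of the vinylogous acid should be alkylated by the hard methylating agent at the C4 oxygen, which keeps the 2-pyranone conjugation (O-methylation of a 4-hydroxy-2-pyranone).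

Step 5
Reactants: 6 methyl 3-chloro-4-methoxy-2-oxo-6-propyl-2H-pyran-5-carboxylate; 7 1,1-dimethoxyethene
Product: 10 methyl 3-chloro-2,4-dimethoxy-6-propylbenzoate, via bridged lactone 8 (not isolated), via trimethoxycyclohexadiene 9 (not isolated)
Conditions: 7 (5 equiv), PhMe, sealed tube, 140 °C
Reagents that add atoms: none
Why: The pyranone acts as an electron-poor diene (C3=C4–C5=C6, lowered in energy by the lactone carbonyl, the C5 ester and the C3 chlorine) and the ketene acetal as the electron-rich 2π partner in an inverse-electron-demand Diels–Alder reaction, concerted but asynchronous or stepwise through a zwitterion, in which the CH2 carbon of 7 bonds to pyranone C6 and the acetal carbon to C3. Bridged lactone 8 then extrudes CO2 by a retro-Diels–Alder reaction and diene 9 eliminates methanol across its CH2–C(OMe)2 unit, which aromatises the ring. The closest known reaction type is the conversion of coumalate-type 2-pyranone-5-carboxylates with 1,1-dialkoxyethenes into 4-alkoxybenzoates; the present diene is more substituted and carries a donor at C4, hence the higher temperature. Ring A is closed by this intermolecular (4+2) cycloaddition, which forms its C3–C4 and C5–C6 bonds (arene numbering) on a six-membered carbocycle whose other four carbons are pyranone C3 to C6. The two bridgehead centres of 8 arise as a racemate and are lost on aromatisation, so no stereocentre has to be controlled. The step needs one regiochemistry, the new methoxy carbon next to the chlorine-bearing carbon, and this is secured by polarisation: C6 is the electrophilic terminus (β to the C5 ester and δ to the lactone carbonyl) and takes the nucleophilic CH2 of 7.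

Step 6
Reactants: 10 methyl 3-chloro-2,4-dimethoxy-6-propylbenzoate
Product: 11 3-chloro-2,4-dimethoxy-6-propylbenzoic acid
Conditions: KOH (5 equiv), DMSO/H2O (4:1), 100 °C; then 2 M HCl
Reagents that add atoms: potassium hydroxide, [K+].[OH-]
Why: Poorly solvated hydroxide in hot aqueous DMSO should saponify the di-ortho-substituted methyl benzoate that resists ordinary conditions, while the electron-rich ring does not allow displacement of chloride or methoxide (ester saponification).

Step 7
Reactants: 12 olivetol (5-pentylbenzene-1,3-diol)
Product: 14 2,4-dihydroxy-6-pentylbenzaldehyde, via aryl iminium chloride 13 (not isolated)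
Conditions: POCl3 (1.2 equiv), DMF, 0 °C (reagent pre-formed); then 12, 0 °C to rt; then H2O, 50 °C
Reagents that add atoms: N,N-dimethylformamide, CN(C)C=O; water, O
Why: The chloroiminium electrophile attacks the resorcinol at the position para to one hydroxyl and ortho to the other (C4 and C6 of olivetol are equivalent) in preference to the crowded position between the hydroxyls, and the iminium salt is hydrolysed to the aldehyde (Vilsmeier–Haack formylation).

Step 8
Reactants: 11 3-chloro-2,4-dimethoxy-6-propylbenzoic acid
Product: 15 3-chloro-2,4-dimethoxy-6-propylbenzoyl chloride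
Conditions: (COCl)2 (1.5 equiv), DMF (cat.), CH2Cl2, 0 °C to rt; volatiles removed, used crude
Reagents that add atoms: oxalyl chloride, ClC(=O)C(Cl)=O
Why: The catalytic chloroiminium species converts the hindered acid into its chloride under neutral conditions that leave the methyl ethers untouched (acid chloride formation).

Step 9
Reactants: 15 3-chloro-2,4-dimethoxy-6-propylbenzoyl chloride; 14 2,4-dihydroxy-6-pentylbenzaldehyde
Product: 16 4-formyl-3-hydroxy-5-pentylphenyl 3-chloro-2,4-dimethoxy-6-propylbenzoate
Conditions: Et3N (1.5 equiv), DMAP (0.1 equiv), CH2Cl2, 0 °C to rt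
Reagents that add atoms: none
Why: The C4 hydroxyl of 14 is unhindered and the more acidic one (para to the formyl group), whereas the C2 hydroxyl is held in a hydrogen bond to the formyl oxygen, so acylation should occur once and at O4 (DMAP-catalysed esterification of a phenol by an acid chloride).

Step 10
Reactants: 16 4-formyl-3-hydroxy-5-pentylphenyl 3-chloro-2,4-dimethoxy-6-propylbenzoate
Product: 17 4-[(3-chloro-2,4-dimethoxy-6-propylbenzoyl)oxy]-2-hydroxy-6-pentylbenzoic acid
Conditions: NaClO2 (3 equiv), NaH2PO4, 2-methylbut-2-ene (20 equiv), t-BuOH/THF/H2O, 0 °C to rt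
Reagents that add atoms: sodium chlorite, [Na+].[O-]Cl=O
Why: Chlorous acid adds to the aldehyde and fragments to the carboxylic acid and HOCl, which the alkene traps before it can chlorinate either ring, and the aryl ester is stable at this mildly acidic pH (Pinnick oxidation).

Step 11
Reactants: 17 4-[(3-chloro-2,4-dimethoxy-6-propylbenzoyl)oxy]-2-hydroxy-6-pentylbenzoic acid
Product: 18 4-[(3-chloro-2-hydroxy-4-methoxy-6-propylbenzoyl)oxy]-2-hydroxy-6-pentylbenzoic acid
Conditions: BCl3 (4 equiv, 1 M in CH2Cl2), CH2Cl2, −78 to 0 °C; then H2O
Reagents that add atoms: none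
Why: BCl3 binds the depside carbonyl oxygen and the neighbouring C2 methoxy oxygen of ring A in a six-membered chelate and chloride removes that methyl group only, the C4 methoxy group having no carbonyl next to it, and the boron esters of phenol and acid are hydrolysed at work-up (chelation-controlled ortho-demethylation of an aryl methyl ether).

**Compound list**

1 | dimethyl 3-oxoglutarate (dimethyl 3-oxopentanedioate) | COC(=O)CC(=O)CC(=O)OC | starting material
2 | butanoyl chloride | CCCC(Cl)=O | starting material
3 | dimethyl 2-butanoyl-3-oxopentanedioate | CCCC(=O)C(C(=O)OC)C(=O)CC(=O)OC | intermediate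
4 | methyl 4-hydroxy-2-oxo-6-propyl-2H-pyran-5-carboxylate | CCCC1=C(C(=O)OC)C(O)=CC(=O)O1 | intermediate
5 | methyl 3-chloro-4-hydroxy-2-oxo-6-propyl-2H-pyran-5-carboxylate | CCCC1=C(C(=O)OC)C(O)=C(Cl)C(=O)O1 | intermediate
6 | methyl 3-chloro-4-methoxy-2-oxo-6-propyl-2H-pyran-5-carboxylate | CCCC1=C(C(=O)OC)C(OC)=C(Cl)C(=O)O1 | intermediate
7 | 1,1-dimethoxyethene | C=C(OC)OC | starting material
8 | methyl 4-chloro-5,8,8-trimethoxy-3-oxo-1-propyl-2-oxabicyclo[2.2.2]oct-5-ene-6-carboxylate (racemic, not isolated) | CCCC12CC(OC)(OC)C(Cl)(C(=O)O1)C(OC)=C2C(=O)OC | intermediate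
9 | methyl 5-chloro-4,4,6-trimethoxy-2-propylcyclohexa-1,5-diene-1-carboxylate (not isolated) | CCCC1=C(C(=O)OC)C(OC)=C(Cl)C(OC)(OC)C1 | intermediate
10 | methyl 3-chloro-2,4-dimethoxy-6-propylbenzoate | CCCc1cc(OC)c(Cl)c(OC)c1C(=O)OC | intermediate
11 | 3-chloro-2,4-dimethoxy-6-propylbenzoic acid | CCCc1cc(OC)c(Cl)c(OC)c1C(=O)O | intermediate
12 | olivetol (5-pentylbenzene-1,3-diol) | CCCCCc1cc(O)cc(O)c1 | starting material
13 | N-[(2,4-dihydroxy-6-pentylphenyl)methylidene]-N-methylmethanaminium chloride (not isolated) | CCCCCc1cc(O)cc(O)c1C=[N+](C)C.[Cl-] | intermediate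
14 | 2,4-dihydroxy-6-pentylbenzaldehyde | CCCCCc1cc(O)cc(O)c1C=O | intermediate
15 | 3-chloro-2,4-dimethoxy-6-propylbenzoyl chloride | CCCc1cc(OC)c(Cl)c(OC)c1C(Cl)=O | intermediate
16 | 4-formyl-3-hydroxy-5-pentylphenyl 3-chloro-2,4-dimethoxy-6-propylbenzoate | CCCCCc1cc(OC(=O)c2c(CCC)cc(OC)c(Cl)c2OC)cc(O)c1C=O | intermediate
17 | 4-[(3-chloro-2,4-dimethoxy-6-propylbenzoyl)oxy]-2-hydroxy-6-pentylbenzoic acid | CCCCCc1cc(OC(=O)c2c(CCC)cc(OC)c(Cl)c2OC)cc(O)c1C(=O)O | intermediate
18 | 4-[(3-chloro-2-hydroxy-4-methoxy-6-propylbenzoyl)oxy]-2-hydroxy-6-pentylbenzoic acid | CCCCCc1cc(OC(=O)c2c(CCC)cc(OC)c(Cl)c2O)cc(O)c1C(=O)O | target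

**Step count**

Total steps: 11. Longest linear sequence: 10 steps (steps 1 to 6 and 8 to 11, from 1 and 2 to 18); the ring B branch (step 7) joins at step 9.

**Steps most likely to fail**

Step 5 (key step). The cycloaddition may not start below the temperature at which the ketene acetal oligomerises. The C4 methoxy group feeds electron density into the diene, and both bonding termini are substituted (C3 by chlorine, C6 by propyl). A first-formed zwitterion might also open the pyranone ring instead of closing at C3.
The fallback sets out from 5 and comes back at 10. It replaces the donor at C4 by an electron-withdrawing sulfonate that later serves as the masked phenol: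
- 5 would be sulfonylated (TsCl, Et3N, CH2Cl2, 0 °C) to methyl 3-chloro-4-[(4-methylbenzenesulfonyl)oxy]-2-oxo-6-propyl-2H-pyran-5-carboxylate F1.
- This more electron-poor diene would be heated with 7 in toluene at 80 to 110 °C. It should pass through methyl 4-chloro-8,8-dimethoxy-5-[(4-methylbenzenesulfonyl)oxy]-3-oxo-1-propyl-2-oxabicyclo[2.2.2]oct-5-ene-6-carboxylate F2 and methyl 5-chloro-4,4-dimethoxy-6-[(4-methylbenzenesulfonyl)oxy]-2-propylcyclohexa-1,5-diene-1-carboxylate F3 to methyl 3-chloro-4-methoxy-2-[(4-methylbenzenesulfonyl)oxy]-6-propylbenzoate F4.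
- Reductive S–O cleavage with Mg in MeOH would give methyl 3-chloro-2-hydroxy-4-methoxy-6-propylbenzoate F5.
- Methylation (Me2SO4, K2CO3, acetone) would return to 10.

Step 11. The demethylation may not stop at the chelated C2 ether. The salicylic acid unit of ring B also binds boron, and the excess reagent and warming then needed could remove the C4 methyl group as well or cleave the depside ester.
The fallback sets out from 11 and comes back at 18. It moves the demethylation ahead of the coupling, where neither a second ring nor the depside ester is present: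
- 11 would be treated with BCl3 (CH2Cl2, −78 to 0 °C) to give 3-chloro-2-hydroxy-4-methoxy-6-propylbenzoic acid F6.
- This acid would be condensed with 14 by trifluoroacetic anhydride in toluene at rt, through 3-chloro-2-hydroxy-4-methoxy-6-propylbenzoic trifluoroacetic anhydride F7. Its own hydroxyl, hydrogen-bonded and flanked by chlorine, should stay unacylated. The product would be 4-formyl-3-hydroxy-5-pentylphenyl 3-chloro-2-hydroxy-4-methoxy-6-propylbenzoate F8.
- Pinnick oxidation under the conditions of step 10 would give 18.

Step 4. Alkylation of the ambident anion may take place at the lactone carbonyl oxygen instead of the C4 oxygen, because in 5 the C4 oxygen is flanked by chlorine and by the ester; this would lead into the isomeric 4-pyranone series.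
The fallback sets out from 4 and comes back at 6. It reverses the order of the two operations:
- 4, whose C4 oxygen has a free neighbour at C3, would be methylated first (Me2SO4, K2CO3, acetone) to methyl 4-methoxy-2-oxo-6-propyl-2H-pyran-5-carboxylate F9.
- The enol ether β-carbon C3, still the only free ring position, would then be chlorinated (N-chlorosuccinimide, DMF, rt to 50 °C) to give 6.

**Further compounds**

F1 | step 5 | methyl 3-chloro-4-[(4-methylbenzenesulfonyl)oxy]-2-oxo-6-propyl-2H-pyran-5-carboxylate | CCCC1=C(C(=O)OC)C(OS(=O)(=O)c2ccc(C)cc2)=C(Cl)C(=O)O1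
F2 | step 5 | methyl 4-chloro-8,8-dimethoxy-5-[(4-methylbenzenesulfonyl)oxy]-3-oxo-1-propyl-2-oxabicyclo[2.2.2]oct-5-ene-6-carboxylate (racemic) | CCCC12CC(OC)(OC)C(Cl)(C(=O)O1)C(OS(=O)(=O)c3ccc(C)cc3)=C2C(=O)OC
F3 | step 5 | methyl 5-chloro-4,4-dimethoxy-6-[(4-methylbenzenesulfonyl)oxy]-2-propylcyclohexa-1,5-diene-1-carboxylate | CCCC1=C(C(=O)OC)C(OS(=O)(=O)c2ccc(C)cc2)=C(Cl)C(OC)(OC)C1
F4 | step 5 | methyl 3-chloro-4-methoxy-2-[(4-methylbenzenesulfonyl)oxy]-6-propylbenzoate | CCCc1cc(OC)c(Cl)c(OS(=O)(=O)c2ccc(C)cc2)c1C(=O)OC
F5 | step 5 | methyl 3-chloro-2-hydroxy-4-methoxy-6-propylbenzoate | CCCc1cc(OC)c(Cl)c(O)c1C(=O)OC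
F6 | step 11 | 3-chloro-2-hydroxy-4-methoxy-6-propylbenzoic acid | CCCc1cc(OC)c(Cl)c(O)c1C(=O)O
F7 | step 11 | 3-chloro-2-hydroxy-4-methoxy-6-propylbenzoic trifluoroacetic anhydride | CCCc1cc(OC)c(Cl)c(O)c1C(=O)OC(=O)C(F)(F)F
F8 | step 11 | 4-formyl-3-hydroxy-5-pentylphenyl 3-chloro-2-hydroxy-4-methoxy-6-propylbenzoate | CCCCCc1cc(OC(=O)c2c(CCC)cc(OC)c(Cl)c2O)cc(O)c1C=O
F9 | step 4 | methyl 4-methoxy-2-oxo-6-propyl-2H-pyran-5-carboxylate | CCCC1=C(C(=O)OC)C(OC)=CC(=O)O1
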